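**Plan**

1. Eudesmane numbering is used: ring A is C1–C5 and C10, ring B is C5–C10, C7 carries C11–C13. The retrosynthesis cuts, in order, the C3–O angelate ester, the C12 oxidation level (acrylate back to isopropenyl), the C3–C4 bond of ring A, the C5–acetyl bond and the C10–C1 bond.
2. Enabling feature: in ring A, C3 (O-bearing) and C4 (tertiary carbinol with CH3, bonded to C5 of the ring B alkene C5=C6) form an acyloin pair, and the chain C3–C2–C1–C10–C5–C4 ties an aldehyde carbon and a ketone carbon 1,6. One umpolung C–C bond formation therefore closes ring A, creates C4 and leaves C3 and C4 at different oxidation levels.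
3. Forward: ring B comes intact from (+)-dihydrocarvone. The C1–C3 chain is added at C10, the ring ketone becomes the C5 enol triflate and then the C5 acetyl group, and ring A is closed last by an aldehyde–ketone benzoin cyclisation. C3 reduction, C12 oxidation, methyl ester and angelate follow.
4. Stereochemistry: C7 from the chiral pool; C10 from an auxiliary-controlled Michael addition; C4 from the key step (relay from C10 through a chair, reinforced by a chiral carbene); C3 from axial hydride delivery; the Z alkene from angelic acid.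

Key step: step 6

Assumption: commercial (+)-dihydrocarvone is (5R)-configured material containing both C2 epimers; C2 is rebuilt in steps 1 and 2, so the mixture is used as such (the SMILES of 1 shows the major 2R,5R isomer).

**Route**

Step 1
Reactants: 1 (+)-dihydrocarvone; 2 (R)-1-phenylethylamine
Product: 3 (5R)-2-methyl-N-[(1R)-1-phenylethyl]-5-(prop-1-en-2-yl)cyclohexan-1-imine
Conditions: cat. TsOH, toluene, reflux, Dean–Stark trap
Reagents that add atoms: none
Why: Ketone–amine condensation with azeotropic removal of water gives the ketimine, and C2 epimerisation through the enamine tautomer is harmless because this centre is rebuilt in step 2.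

Step 2
Reactants: 3 imine; 4 acrylonitrile
Product: 6 3-[(1S,4R)-1-methyl-2-oxo-4-(prop-1-en-2-yl)cyclohexyl]propanenitrile, via Michael adduct imine 5 (not isolated)
Conditions: THF, 60 °C; then 20% aq. AcOH, rt
Reagents that add atoms: water, O
Why: Asymmetric Michael addition of a chiral imine through its more substituted secondary enamine tautomer (aza-ene-like transition state with internal N–H transfer) should build the C10 quaternary centre regioselectively, with the (R)-1-phenylethyl group shielding one enamine face so that the cyanoethyl chain enters trans to the isopropenyl group, and mild acid hydrolysis returns the ketone.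

Step 3
Reactants: 6 keto nitrile
Product: 7 (3R,6S)-6-(2-cyanoethyl)-6-methyl-3-(prop-1-en-2-yl)cyclohex-1-en-1-yl trifluoromethanesulfonate
Conditions: KN(SiMe3)2, THF, −78 °C; then N-(5-chloropyridin-2-yl)bis(trifluoromethanesulfonimide), −78 to −40 °C
Reagents that add atoms: N-(5-chloropyridin-2-yl)bis(trifluoromethanesulfonimide), FC(F)(F)S(=O)(=O)N(c1ccc(Cl)cn1)S(=O)(=O)C(F)(F)F
Why: The ketone can enolise only towards C6 (C10 is quaternary) and is far more acidic than the nitrile α-CH2, so kinetic deprotonation and O-sulfonylation (enolate triflation) should give a single enol triflate.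

Step 4
Reactants: 7 enol triflate nitrile
Product: 8 (3R,6S)-6-methyl-6-(3-oxopropyl)-3-(prop-1-en-2-yl)cyclohex-1-en-1-yl trifluoromethanesulfonate
Conditions: i-Bu2AlH, CH2Cl2, −78 °C; then 1 M aq. HCl, 0 °C
Reagents that add atoms: water, O
Why: i-Bu2AlH adds once to the nitrile to give an N-aluminated imine that is hydrolysed to the aldehyde on acidic work-up (partial nitrile reduction), while the enol triflate and the isopropenyl group are inert at −78 °C.

Step 5
Reactants: 8 aldehyde enol triflate; 9 tributyl(1-ethoxyvinyl)stannane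
Product: 11 3-[(1S,4R)-2-acetyl-1-methyl-4-(prop-1-en-2-yl)cyclohex-2-en-1-yl]propanal, via enol ether 10 (not isolated)
Conditions: Pd(PPh3)4 (5 mol%), LiCl, THF, 65 °C; then 1 M aq. HCl, THF, 0 °C
Reagents that add atoms: water, O
Why: Stille coupling of the enol triflate (oxidative addition to zerovalent palladium, chloride-assisted transmetallation) installs a 1-ethoxyvinyl group that dilute acid hydrolyses to the C5 acetyl group, and the aldehyde is tolerated.

Step 6
Reactants: 11 keto aldehyde
Product: 12 (1R,4aS,7R)-1-hydroxy-1,4a-dimethyl-7-(prop-1-en-2-yl)-3,4,4a,5,6,7-hexahydronaphthalen-2(1H)-one (4β-hydroxyeudesma-5,11-dien-3-one)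
Conditions: aminoindanol-derived N-pentafluorophenyl triazolium tetrafluoroborate (15 mol%, the antipode matched to the substrate bias), Et3N (15 mol%), degassed toluene, rt
Reagents that add atoms: none
Why: Proposed new method: the triazolylidene adds to the aldehyde carbon C3 and proton transfer gives the enaminol acyl-anion equivalent, whose C3 attacks the carbonyl carbon C4 of the acetyl group in a 1,2-fashion; proton transfer and loss of the carbene then leave the C3 ketone and the C4 tertiary alcohol. The closest known reaction type is the carbene-catalysed intramolecular crossed aldehyde–ketone benzoin cyclisation of keto aldehydes to six-membered α-ketols, established for aryl and saturated alkyl ketones but not for a ketone conjugated with a ring alkene that offers a competing 1,4-site. Ring A closes in the 6-exo-trig mode at the C4 carbonyl. C4 is controlled by C10 through a chair-like transition state: the pseudo-equatorial C7 isopropenyl group holds ring B in the half-chair with the C10 methyl pseudo-axial and the chain pseudo-equatorial, the acetyl CH3 takes the equatorial site beside H6 and the carbonyl oxygen the axial site, so the OH ends on the face of the C10 methyl (4R), and the antipode of the chiral triazolium salt is chosen to reinforce this preference. The step needs 1,2- over 1,4-chemoselectivity and no aldol chemistry: attack at C6 would be a 6-endo closure to a bridged bicyclo[3.3.1]nonane with C6 shielded by the C7 substituent, and the tertiary amine is too weak a base to enolise the aldehyde or the methyl ketone. Since benzoin addition is reversible, the product with an axial OH/CH3 contact rather than an axial CH3/CH3 contact across ring A should also be the thermodynamically preferred epimer.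

Step 7
Reactants: 12 α-ketol
Product: 13 (1R,2S,4aS,7R)-1,4a-dimethyl-7-(prop-1-en-2-yl)-1,2,3,4,4a,5,6,7-octahydronaphthalene-1,2-diol (eudesma-5,11-diene-3β,4β-diol)
Conditions: NaBH4, MeOH, −20 °C
Reagents that add atoms: none
Why: In this substrate-controlled reduction of a cyclic α-ketol, hydride should attack the C3 ketone of the ring A chair axially from the face opposite the axial C4–OH and the axial C10 methyl, giving the equatorial 3β-alcohol cis to the 4β-OH, while the low temperature keeps the α-ketol from rearranging.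

Step 8
Reactants: 13 diol
Product: 15 2-[(2R,4aS,7S,8R)-7,8-dihydroxy-4a,8-dimethyl-2,3,4,4a,5,6,7,8-octahydronaphthalen-2-yl]prop-2-enal, via allylic alcohol 14 (not isolated)
Conditions: SeO2 (0.3 equiv), t-BuOOH, CH2Cl2, rt; filtration; then MnO2, CH2Cl2, rt
Reagents that add atoms: selenium dioxide, O=[Se]=O (oxygen donor, regenerated by tert-butyl hydroperoxide, CC(C)(C)OO)
Why: Selenium dioxide allylic oxidation (ene reaction then [2,3]-sigmatropic shift) should attack the isopropenyl group at its methyl group, because the C7–H lies in the nodal plane of that alkene and the C5=C6 alkene has no hydrogen on the allylic carbons of its more substituted end (C4 and C10 are quaternary), and MnO2 then oxidises only the primary allylic alcohol.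

Step 9
Reactants: 15 enal
Product: 16 2-[(2R,4aS,7S,8R)-7,8-dihydroxy-4a,8-dimethyl-2,3,4,4a,5,6,7,8-octahydronaphthalen-2-yl]prop-2-enoic acid
Conditions: NaClO2, NaH2PO4, 2-methylbut-2-ene, t-BuOH/H2O, 0 °C to rt
Reagents that add atoms: sodium chlorite, [Na+].[O-]Cl=O
Why: Pinnick oxidation converts the enal into the acrylic acid under buffered conditions, with 2-methylbut-2-ene trapping HOCl so that the C5=C6 alkene and the diol are untouched.

Step 10
Reactants: 16 acid
Product: 17 methyl 2-[(2R,4aS,7S,8R)-7,8-dihydroxy-4a,8-dimethyl-2,3,4,4a,5,6,7,8-octahydronaphthalen-2-yl]prop-2-enoate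
Conditions: MeI, K2CO3, DMF, rt
Reagents that add atoms: iodomethane, CI
Why: SN2 O-methylation of the potassium carboxylate is selective over the neutral hydroxyl groups, and the carbonate base does not deprotonate C7, whose anion would gain no stabilisation from an ester placed on the central carbon of the allyl system.

Step 11
Reactants: 17 diol methyl ester; 18 angelic acid
Product: 20 methyl 2-[(2R,4aS,7S,8R)-8-hydroxy-4a,8-dimethyl-7-{[(2Z)-2-methylbut-2-enoyl]oxy}-2,3,4,4a,5,6,7,8-octahydronaphthalen-2-yl]prop-2-enoate (target), via mixed anhydride 19 (not isolated)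
Conditions: 18, 2,4,6-Cl3C6H2COCl, Et3N, toluene, rt; then 17, toluene, 80 °C
Reagents that add atoms: none
Why: Yamaguchi esterification through the mixed anhydride without a nucleophilic pyridine catalyst should acylate only the secondary equatorial 3β-OH (the tertiary C4–OH is inert) and carry the Z geometry of angelic acid through unchanged.

**Compound list**

1 | (+)-dihydrocarvone, (2R,5R)-2-methyl-5-(prop-1-en-2-yl)cyclohexan-1-one | CC(=C)[C@H]1CC(=O)[C@H](C)CC1 | starting material
2 | (R)-1-phenylethylamine | C[C@@H](N)c1ccccc1 | starting material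
3 | (5R)-2-methyl-N-[(1R)-1-phenylethyl]-5-(prop-1-en-2-yl)cyclohexan-1-imine (C2 epimers) | CC(=C)[C@H]1CC(=N[C@H](C)c2ccccc2)C(C)CC1 | intermediate
4 | acrylonitrile | C=CC#N | starting material
5 | 3-[(1S,4R)-1-methyl-2-{[(1R)-1-phenylethyl]imino}-4-(prop-1-en-2-yl)cyclohexyl]propanenitrile | CC(=C)[C@H]1CC(=N[C@H](C)c2ccccc2)[C@](C)(CCC#N)CC1 | intermediate
6 | 3-[(1S,4R)-1-methyl-2-oxo-4-(prop-1-en-2-yl)cyclohexyl]propanenitrile | CC(=C)[C@H]1CC(=O)[C@](C)(CCC#N)CC1 | intermediate
7 | (3R,6S)-6-(2-cyanoethyl)-6-methyl-3-(prop-1-en-2-yl)cyclohex-1-en-1-yl trifluoromethanesulfonate | CC(=C)[C@H]1C=C(OS(=O)(=O)C(F)(F)F)[C@](C)(CCC#N)CC1 | intermediate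
8 | (3R,6S)-6-methyl-6-(3-oxopropyl)-3-(prop-1-en-2-yl)cyclohex-1-en-1-yl trifluoromethanesulfonate | CC(=C)[C@H]1C=C(OS(=O)(=O)C(F)(F)F)[C@](C)(CCC=O)CC1 | intermediate
9 | tributyl(1-ethoxyvinyl)stannane | CCCC[Sn](CCCC)(CCCC)C(=C)OCC | starting material
10 | 3-[(1S,4R)-2-(1-ethoxyethenyl)-1-methyl-4-(prop-1-en-2-yl)cyclohex-2-en-1-yl]propanal | CC(=C)[C@H]1C=C(C(=C)OCC)[C@](C)(CCC=O)CC1 | intermediate
11 | 3-[(1S,4R)-2-acetyl-1-methyl-4-(prop-1-en-2-yl)cyclohex-2-en-1-yl]propanal | CC(=C)[C@H]1C=C(C(C)=O)[C@](C)(CCC=O)CC1 | intermediate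
12 | (1R,4aS,7R)-1-hydroxy-1,4a-dimethyl-7-(prop-1-en-2-yl)-3,4,4a,5,6,7-hexahydronaphthalen-2(1H)-one | CC(=C)[C@H]1C=C2[C@](C)(CCC(=O)[C@]2(C)O)CC1 | intermediate
13 | (1R,2S,4aS,7R)-1,4a-dimethyl-7-(prop-1-en-2-yl)-1,2,3,4,4a,5,6,7-octahydronaphthalene-1,2-diol | CC(=C)[C@H]1C=C2[C@](C)(CC[C@H](O)[C@]2(C)O)CC1 | intermediate
14 | 2-[(2R,4aS,7S,8R)-7,8-dihydroxy-4a,8-dimethyl-2,3,4,4a,5,6,7,8-octahydronaphthalen-2-yl]prop-2-en-1-ol | OCC(=C)[C@H]1C=C2[C@](C)(CC[C@H](O)[C@]2(C)O)CC1 | intermediate
15 | 2-[(2R,4aS,7S,8R)-7,8-dihydroxy-4a,8-dimethyl-2,3,4,4a,5,6,7,8-octahydronaphthalen-2-yl]prop-2-enal | O=CC(=C)[C@H]1C=C2[C@](C)(CC[C@H](O)[C@]2(C)O)CC1 | intermediate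
16 | 2-[(2R,4aS,7S,8R)-7,8-dihydroxy-4a,8-dimethyl-2,3,4,4a,5,6,7,8-octahydronaphthalen-2-yl]prop-2-enoic acid | OC(=O)C(=C)[C@H]1C=C2[C@](C)(CC[C@H](O)[C@]2(C)O)CC1 | intermediate
17 | methyl 2-[(2R,4aS,7S,8R)-7,8-dihydroxy-4a,8-dimethyl-2,3,4,4a,5,6,7,8-octahydronaphthalen-2-yl]prop-2-enoate | COC(=O)C(=C)[C@H]1C=C2[C@](C)(CC[C@H](O)[C@]2(C)O)CC1 | intermediate
18 | angelic acid, (2Z)-2-methylbut-2-enoic acid | C/C=C(/C)C(=O)O | starting material
19 | (2Z)-2-methylbut-2-enoic 2,4,6-trichlorobenzoic anhydride | C/C=C(/C)C(=O)OC(=O)c1c(Cl)cc(Cl)cc1Cl | intermediate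
20 | methyl 2-[(2R,4aS,7S,8R)-8-hydroxy-4a,8-dimethyl-7-{[(2Z)-2-methylbut-2-enoyl]oxy}-2,3,4,4a,5,6,7,8-octahydronaphthalen-2-yl]prop-2-enoate | C=C(C(=O)OC)[C@H]1C=C2[C@](C)(CC[C@H](OC(=O)/C(C)=C\C)[C@]2(C)O)CC1 | target

**Count and risks**

Total step count: 11. Longest linear sequence: 11 steps (1 to 20).

Steps most likely to fail:

Step 6. The acyl-anion equivalent may add in a conjugate sense at C6, the hindered cross-conjugated ketone may not be attacked at a useful rate, or the facial selectivity at C4 may be poor. The fallback uses known chemistry and forms the C4–C5 bond of ring A instead of the C3–C4 bond; it sets out from 8 and comes back at 12. 1-Ethoxyvinyllithium (ethyl vinyl ether, t-BuLi, THF, −78 °C) adds to the aldehyde of 8 to give the enol ether carbinol F1. Dilute aqueous HCl hydrolyses it to the α-hydroxy methyl ketone F2 (both C3 epimers), and TBSCl/imidazole gives the silyl ether F3. An intramolecular Nozaki–Hiyama–Kishi reaction (CrCl2, cat. NiCl2, DMF) adds the C5 alkenylchromium derived from the enol triflate to the methyl ketone and gives the ring-closed tertiary alcohol F4. Bu4NF frees the diol F5 (C3 epimers), and oxidation of the secondary carbinol with 2-iodoxybenzoic acid converges both epimers on ketol 12.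

Step 8. The ene step may abstract the doubly allylic C7–H instead of a methyl hydrogen, or over-oxidation may occur in the presence of the free diol. The fallback places the allylic oxidation before the C5=C6 alkene exists; it sets out from 6 and comes back at 14, which MnO2 oxidises to 15 as in step 8. SeO2/t-BuOOH converts 6 into the allylic alcohol F6 and TBSCl/imidazole gives the silyl ether F7. The main sequence is then repeated on this series: enolate triflation gives the enol triflate F8, i-Bu2AlH gives the aldehyde F9, and Stille coupling with 9 gives the enol ether F10. Oxalic acid on wet silica (to spare the silyl ether) hydrolyses it to the keto aldehyde F11, the benzoin cyclisation gives the ketol F12 and NaBH4 gives the diol F13. Bu4NF then releases triol 14.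

Step 11. The angeloyl group may isomerise from Z to E during activation, or acylation next to the fully substituted C4 may be sluggish. The fallback builds the Z alkene after the ester bond is made; it sets out from 17 and arrives at 20. DCC/cat. DMAP esterification of 17 with 2-[bis(2,2,2-trifluoroethoxy)phosphoryl]propanoic acid gives the phosphonate ester F14. Still–Gennari olefination (KN(SiMe3)2, 18-crown-6, THF, −78 °C, then acetaldehyde) should then give the Z-configured 2-methylbut-2-enoate 20 directly.

**Further compounds**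

F1 | step 6 | (3R,6S)-6-(4-ethoxy-3-hydroxypent-4-en-1-yl)-6-methyl-3-(prop-1-en-2-yl)cyclohex-1-en-1-yl trifluoromethanesulfonate (C3 epimers) | CC(=C)[C@H]1C=C(OS(=O)(=O)C(F)(F)F)[C@](C)(CCC(O)C(=C)OCC)CC1
F2 | step 6 | (3R,6S)-6-(3-hydroxy-4-oxopentyl)-6-methyl-3-(prop-1-en-2-yl)cyclohex-1-en-1-yl trifluoromethanesulfonate (C3 epimers) | CC(=C)[C@H]1C=C(OS(=O)(=O)C(F)(F)F)[C@](C)(CCC(O)C(C)=O)CC1
F3 | step 6 | (3R,6S)-6-[3-(tert-butyldimethylsilyloxy)-4-oxopentyl]-6-methyl-3-(prop-1-en-2-yl)cyclohex-1-en-1-yl trifluoromethanesulfonate (C3 epimers) | CC(=C)[C@H]1C=C(OS(=O)(=O)C(F)(F)F)[C@](C)(CCC(O[Si](C)(C)C(C)(C)C)C(C)=O)CC1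
F4 | step 6 | 3-(tert-butyldimethylsilyloxy)eudesma-5,11-dien-4β-ol (C3 epimers; 4R,7R,10S) | CC(=C)[C@H]1C=C2[C@](C)(CCC(O[Si](C)(C)C(C)(C)C)[C@]2(C)O)CC1
F5 | step 6 | eudesma-5,11-diene-3,4β-diol (C3 epimers; 4R,7R,10S) | CC(=C)[C@H]1C=C2[C@](C)(CCC(O)[C@]2(C)O)CC1
F6 | step 8 | 3-[(1S,4R)-4-(3-hydroxyprop-1-en-2-yl)-1-methyl-2-oxocyclohexyl]propanenitrile | OCC(=C)[C@H]1CC(=O)[C@](C)(CCC#N)CC1
F7 | step 8 | 3-[(1S,4R)-4-[3-(tert-butyldimethylsilyloxy)prop-1-en-2-yl]-1-methyl-2-oxocyclohexyl]propanenitrile | CC(C)(C)[Si](C)(C)OCC(=C)[C@H]1CC(=O)[C@](C)(CCC#N)CC1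
F8 | step 8 | (3R,6S)-3-[3-(tert-butyldimethylsilyloxy)prop-1-en-2-yl]-6-(2-cyanoethyl)-6-methylcyclohex-1-en-1-yl trifluoromethanesulfonate | CC(C)(C)[Si](C)(C)OCC(=C)[C@H]1C=C(OS(=O)(=O)C(F)(F)F)[C@](C)(CCC#N)CC1
F9 | step 8 | (3R,6S)-3-[3-(tert-butyldimethylsilyloxy)prop-1-en-2-yl]-6-methyl-6-(3-oxopropyl)cyclohex-1-en-1-yl trifluoromethanesulfonate | CC(C)(C)[Si](C)(C)OCC(=C)[C@H]1C=C(OS(=O)(=O)C(F)(F)F)[C@](C)(CCC=O)CC1
F10 | step 8 | 3-[(1S,4R)-4-[3-(tert-butyldimethylsilyloxy)prop-1-en-2-yl]-2-(1-ethoxyethenyl)-1-methylcyclohex-2-en-1-yl]propanal | CC(C)(C)[Si](C)(C)OCC(=C)[C@H]1C=C(C(=C)OCC)[C@](C)(CCC=O)CC1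
F11 | step 8 | 3-[(1S,4R)-2-acetyl-4-[3-(tert-butyldimethylsilyloxy)prop-1-en-2-yl]-1-methylcyclohex-2-en-1-yl]propanal | CC(C)(C)[Si](C)(C)OCC(=C)[C@H]1C=C(C(C)=O)[C@](C)(CCC=O)CC1
F12 | step 8 | 12-(tert-butyldimethylsilyloxy)-4β-hydroxyeudesma-5,11(13)-dien-3-one (4R,7R,10S) | CC(C)(C)[Si](C)(C)OCC(=C)[C@H]1C=C2[C@](C)(CCC(=O)[C@]2(C)O)CC1
F13 | step 8 | 12-(tert-butyldimethylsilyloxy)eudesma-5,11(13)-diene-3β,4β-diol (3S,4R,7R,10S) | CC(C)(C)[Si](C)(C)OCC(=C)[C@H]1C=C2[C@](C)(CC[C@H](O)[C@]2(C)O)CC1
F14 | step 11 | methyl 3β-{2-[bis(2,2,2-trifluoroethoxy)phosphoryl]propanoyloxy}-4β-hydroxyeudesma-5,11(13)-dien-12-oate (3S,4R,7R,10S) | COC(=O)C(=C)[C@H]1C=C2[C@](C)(CC[C@H](OC(=O)C(C)P(=O)(OCC(F)(F)F)OCC(F)(F)F)[C@]2(C)O)CC1
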